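**Retrosynthetic overview**

1. Bonnaniol is (2R,3R)-6-geranyl-3,5,7,4'-tetrahydroxyflavanone. The enabling feature is that C8a (bearing O1) and C4a (bearing the C4 carbonyl) are neighbours in ring A, flanked unequally by C8–H and C5–O. The chain O1–C2–C3–C4 of ring C maps onto a 3-arylglycidate (carboxylate O = O1, carboxyl C = C4, epoxide carbons = C3 and C2).
2. Key disconnection: O1–C2 (epoxide opening with inversion at C2), together with C4–C4a and O1–C8a. This leads back to the aryne C4a≡C8a of a 2-geranylphloroglucinol bis-MOM ether and potassium (2R,3S)-3-[4-(methoxymethoxy)phenyl]glycidate.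
3. The aryne precursor (a 2-silylaryl triflate) comes from phloroglucinol. Its parent phenol is C2-symmetric (geranyl para to OH), so both ortho positions are equivalent and no 6- versus 8-geranyl question arises.
4. The glycidate comes from methyl p-coumarate by MOM protection, Shi epoxidation and saponification.
5. Ring order: rings A and B are bought as benzene rings; ring C is the only ring made, in the key step; global MOM removal ends the route.

Key step: step 11

Remark: the L-fructose-derived diacetate ketone (enantiomer of the usual D-fructose-derived epoxidation catalyst) is taken to deliver the (2R,3S)-epoxide, by analogy with the (2S,3R) sense recalled for the D-series ketone with trans-cinnamate esters. Geranyl = (2E)-3,7-dimethylocta-2,6-dien-1-yl throughout.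

**Route**

Step 1
Reactants: 1 phloroglucinol (benzene-1,3,5-triol)
Product: 2 3,5-bis(methoxymethoxy)phenol
Conditions: MOMCl (2.0 equiv), i-Pr2NEt, THF–DMF, 0 °C → rt; chromatography
Reagents that add atoms: chloromethyl methyl ether, COCCl
Why: Statistical O-alkylation (Williamson type) of a threefold-symmetric triol, so only one bis-ether can form and it should be separable from the mono- and tris-ethers.

Step 2
Reactants: 2 3,5-bis(methoxymethoxy)phenol
Product: 3 [3,5-bis(methoxymethoxy)phenoxy]tri(propan-2-yl)silane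
Conditions: TIPSCl, imidazole, DMF, rt
Reagents that add atoms: chlorotri(propan-2-yl)silane, CC(C)[Si](Cl)(C(C)C)C(C)C
Why: Silylation of the remaining phenol gives a bulky, poorly coordinating ether that is stable to alkyllithiums and steers the next metalation away from its own ortho positions.

Step 3
Reactants: 3 [3,5-bis(methoxymethoxy)phenoxy]tri(propan-2-yl)silane; 4 geranyl bromide [(2E)-1-bromo-3,7-dimethylocta-2,6-diene]
Product: 6 [4-geranyl-3,5-bis(methoxymethoxy)phenoxy]tri(propan-2-yl)silane, via aryllithium 5 (not isolated)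
Conditions: n-BuLi, THF, 0 °C; then 4, −78 °C → rt
Reagents that add atoms: none
Why: Directed ortho-metalation at the ring carbon flanked by both OMOM groups (cooperative chelation), then SN2 alkylation by the primary allylic bromide, which should keep the E geometry of the chain.

Step 4
Reactants: 6 [4-geranyl-3,5-bis(methoxymethoxy)phenoxy]tri(propan-2-yl)silane
Product: 7 4-geranyl-3,5-bis(methoxymethoxy)phenol
Conditions: Bu4NF, AcOH, THF, 0 °C → rt
Reagents that add atoms: none
Why: Fluoride cleavage of the aryl silyl ether, buffered with acetic acid so that the MOM ethers and the diene should stay untouched.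

Step 5
Reactants: 7 4-geranyl-3,5-bis(methoxymethoxy)phenol
Product: 8 4-geranyl-3,5-bis(methoxymethoxy)phenyl N-(propan-2-yl)carbamate
Conditions: i-PrNCO, Et3N (cat.), CH2Cl2, rt
Reagents that add atoms: isopropyl isocyanate (2-isocyanatopropane), CC(C)N=C=O
Why: Base-catalysed addition of the phenol to the isocyanate installs a strong ortho-directing group that can later be removed under mild base.

Step 6
Reactants: 8 4-geranyl-3,5-bis(methoxymethoxy)phenyl N-(propan-2-yl)carbamate
Product: 12 4-geranyl-3,5-bis(methoxymethoxy)-2-(trimethylsilyl)phenyl N-(propan-2-yl)carbamate, via N-silyl carbamate 9 (not isolated), via aryllithium 10 (not isolated), via disilyl carbamate 11 (not isolated)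
Conditions: TBSOTf, TMEDA, Et2O, 0 °C → rt; then n-BuLi, TMEDA, −78 °C; then TMSCl, −78 °C → rt; aq. NH4Cl
Reagents that add atoms: chlorotrimethylsilane, C[Si](C)(C)Cl
Why: Directed ortho-metalation in which in-situ N-silylation masks the N–H, the O-carbamate and the neighbouring OMOM group direct lithiation to the position between them (both such positions are equivalent), and C-silylation followed by aqueous N-desilylation should give 12.

Step 7
Reactants: 12 4-geranyl-3,5-bis(methoxymethoxy)-2-(trimethylsilyl)phenyl N-(propan-2-yl)carbamate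
Product: 14 4-geranyl-3,5-bis(methoxymethoxy)-2-(trimethylsilyl)phenyl trifluoromethanesulfonate, via silyl phenol 13 (not isolated)
Conditions: DBU, Et2NH, MeCN, 40 °C; then PhNTf2, rt
Reagents that add atoms: N-phenylbis(trifluoromethanesulfonimide), O=S(=O)(N(c1ccccc1)S(=O)(=O)C(F)(F)F)C(F)(F)F
Why: DBU triggers E1cB loss of the carbamoyl group, which diethylamine takes up as a urea, and the released phenoxide is triflated in the same pot (established one-pot route from N-monoalkyl aryl carbamates to 2-silylaryl triflates).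

Step 8
Reactants: 15 methyl (2E)-3-(4-hydroxyphenyl)prop-2-enoate (methyl p-coumarate)
Product: 16 methyl (2E)-3-[4-(methoxymethoxy)phenyl]prop-2-enoate
Conditions: MOMCl, i-Pr2NEt, CH2Cl2, 0 °C → rt
Reagents that add atoms: chloromethyl methyl ether, COCCl
Why: O-Alkylation of the phenol gives a MOM ether that is stable to the oxidant, to base and to fluoride and is removed together with the other two at the end.

Step 9
Reactants: 16 methyl (2E)-3-[4-(methoxymethoxy)phenyl]prop-2-enoate
Product: 17 methyl (2R,3S)-3-[4-(methoxymethoxy)phenyl]oxirane-2-carboxylate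
Conditions: L-fructose-derived diacetate ketone (4,5-di-O-acetyl-1,2-O-isopropylidene-β-L-erythro-hexo-2,3-diulo-2,6-pyranose, 25 mol%), KHSO5 (as Oxone), NaHCO3, Bu4NHSO4, MeCN–aq. Na2H2EDTA, 0 °C
Reagents that add atoms: potassium peroxymonosulfate, [K+].[O-]S(=O)(=O)OO
Why: Shi epoxidation with the ketone variant made for electron-poor alkenes, in which the chiral dioxirane delivers oxygen to one face of the trans enoate through a spiro transition state; the catalyst enantiomer sets both centres as (2R,3S) and the trans geometry comes from the E alkene.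

Step 10
Reactants: 17 methyl (2R,3S)-3-[4-(methoxymethoxy)phenyl]oxirane-2-carboxylate
Product: 18 potassium (2R,3S)-3-[4-(methoxymethoxy)phenyl]oxirane-2-carboxylate
Conditions: KOH (1.0 equiv), MeOH, 0 °C → rt; evaporation, trituration with Et2O, drying in vacuo
Reagents that add atoms: potassium hydroxide, [K+].[OH-]
Why: Ester saponification with one equivalent of base touches neither stereocentre, and the acid is kept as its dry potassium salt because free 3-arylglycidic acids decarboxylate and the next step must be free of proton sources.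

Step 11
Reactants: 14 4-geranyl-3,5-bis(methoxymethoxy)-2-(trimethylsilyl)phenyl trifluoromethanesulfonate; 18 potassium (2R,3S)-3-[4-(methoxymethoxy)phenyl]oxirane-2-carboxylate
Product: 22 (2R,3R)-6-geranyl-3-hydroxy-5,7-bis(methoxymethoxy)-2-[4-(methoxymethoxy)phenyl]-2,3-dihydro-4H-chromen-4-one, via aryne 19 (not isolated), via aryl anion 20 (not isolated), via epoxy ketone phenoxide 21 (not isolated)
Conditions: CsF (3 equiv), 18-crown-6, THF, 25 °C, 14 added over 4 h to 18 (2 equiv); then AcOH, 0 °C
Reagents that add atoms: none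
Why: Proposed new method: fluoride turns 14 into aryne 19, the carboxylate oxygen of 18 adds to C8a, the resulting C4a aryl anion 20 (no proton source present) attacks its own ester carbonyl through a four-membered alkoxide that reopens by C–O cleavage (O-to-C acyl shift) to the 2-acylphenoxide 21, and this phenoxide opens the epoxide at the benzylic carbon, forming the O1–C2 bond and ring C. The closest known reaction type is the insertion of arynes into the C–O bond of carboxylic acids to give 2-hydroxyaryl ketones, which with acrylic acids runs on to chroman-4-ones by oxa-Michael closure; new here are the glycidate salt and the epoxide-opening terminus, itself the established way in which 2'-hydroxychalcone epoxides close to trans-dihydroflavonols. Ring C closes in a 6-endo-tet mode (attack at the epoxide carbon distal to the carbonyl). C3 is not touched and keeps the (R) configuration of the glycidate α-carbon, while C2 becomes (R) by SN2 inversion of the (S) benzylic epoxide carbon, which gives the 2,3-trans, diequatorial and thermodynamically preferred isomer. The aryne regiochemistry is secured by the groups beside the triple bond: the OMOM group on C5 withdraws inductively and distorts the aryne so that the nucleophile enters at the remote carbon C8a (only C8–H beside it) and the charge develops at C4a next to oxygen, as in 3-alkoxybenzynes, and the same group shields C4a sterically. 6-endo over 5-exo opening is secured by the 4-(methoxymethoxy)phenyl group, which makes the benzylic C–O bond the one that is activated in the transition state, and slow addition of 14 to an excess of 18 keeps the aryne concentration low so that neither 21 nor the product alkoxide should be O-arylated.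

Step 12
Reactants: 22 (2R,3R)-6-geranyl-3-hydroxy-5,7-bis(methoxymethoxy)-2-[4-(methoxymethoxy)phenyl]-2,3-dihydro-4H-chromen-4-one
Product: 23 bonnaniol, (2R,3R)-6-geranyl-3,5,7-trihydroxy-2-(4-hydroxyphenyl)-2,3-dihydro-4H-chromen-4-one
Conditions: HCl (3 M aq.), MeOH, 45 °C, argon
Reagents that add atoms: none
Why: Acid-catalysed acetal methanolysis of the three aryl MOM ethers under brief, dilute conditions that the trisubstituted alkenes should tolerate; the 2,3-trans arrangement is the thermodynamic one, so neither stereocentre is expected to drift.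

**Compound list**

1 | phloroglucinol | Oc1cc(O)cc(O)c1 | starting material
2 | 3,5-bis(methoxymethoxy)phenol | COCOc1cc(O)cc(OCOC)c1 | intermediate
3 | [3,5-bis(methoxymethoxy)phenoxy]tri(propan-2-yl)silane | COCOc1cc(O[Si](C(C)C)(C(C)C)C(C)C)cc(OCOC)c1 | intermediate
4 | geranyl bromide, (2E)-1-bromo-3,7-dimethylocta-2,6-diene | CC(C)=CCC/C(C)=C/CBr | starting material
5 | {2,6-bis(methoxymethoxy)-4-[tri(propan-2-yl)silyloxy]phenyl}lithium | COCOc1cc(O[Si](C(C)C)(C(C)C)C(C)C)cc(OCOC)c1[Li] | intermediate
6 | [4-geranyl-3,5-bis(methoxymethoxy)phenoxy]tri(propan-2-yl)silane | COCOc1cc(O[Si](C(C)C)(C(C)C)C(C)C)cc(OCOC)c1C/C=C(\C)CCC=C(C)C | intermediate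
7 | 4-geranyl-3,5-bis(methoxymethoxy)phenol | COCOc1cc(O)cc(OCOC)c1C/C=C(\C)CCC=C(C)C | intermediate
8 | 4-geranyl-3,5-bis(methoxymethoxy)phenyl N-(propan-2-yl)carbamate | COCOc1cc(OC(=O)NC(C)C)cc(OCOC)c1C/C=C(\C)CCC=C(C)C | intermediate
9 | 4-geranyl-3,5-bis(methoxymethoxy)phenyl N-(tert-butyldimethylsilyl)-N-(propan-2-yl)carbamate | COCOc1cc(OC(=O)N(C(C)C)[Si](C)(C)C(C)(C)C)cc(OCOC)c1C/C=C(\C)CCC=C(C)C | intermediate
10 | 2-lithio derivative of 9 (lithium between the carbamate oxygen and an OMOM group) | COCOc1cc(OC(=O)N(C(C)C)[Si](C)(C)C(C)(C)C)c([Li])c(OCOC)c1C/C=C(\C)CCC=C(C)C | intermediate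
11 | 4-geranyl-3,5-bis(methoxymethoxy)-2-(trimethylsilyl)phenyl N-(tert-butyldimethylsilyl)-N-(propan-2-yl)carbamate | COCOc1cc(OC(=O)N(C(C)C)[Si](C)(C)C(C)(C)C)c([Si](C)(C)C)c(OCOC)c1C/C=C(\C)CCC=C(C)C | intermediate
12 | 4-geranyl-3,5-bis(methoxymethoxy)-2-(trimethylsilyl)phenyl N-(propan-2-yl)carbamate | COCOc1cc(OC(=O)NC(C)C)c([Si](C)(C)C)c(OCOC)c1C/C=C(\C)CCC=C(C)C | intermediate
13 | 4-geranyl-3,5-bis(methoxymethoxy)-2-(trimethylsilyl)phenol | COCOc1cc(O)c([Si](C)(C)C)c(OCOC)c1C/C=C(\C)CCC=C(C)C | intermediate
14 | 4-geranyl-3,5-bis(methoxymethoxy)-2-(trimethylsilyl)phenyl trifluoromethanesulfonate | COCOc1cc(OS(=O)(=O)C(F)(F)F)c([Si](C)(C)C)c(OCOC)c1C/C=C(\C)CCC=C(C)C | intermediate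
15 | methyl (2E)-3-(4-hydroxyphenyl)prop-2-enoate | COC(=O)/C=C/c1ccc(O)cc1 | starting material
16 | methyl (2E)-3-[4-(methoxymethoxy)phenyl]prop-2-enoate | COC(=O)/C=C/c1ccc(OCOC)cc1 | intermediate
17 | methyl (2R,3S)-3-[4-(methoxymethoxy)phenyl]oxirane-2-carboxylate | COC(=O)[C@@H]1O[C@H]1c1ccc(OCOC)cc1 | intermediate
18 | potassium (2R,3S)-3-[4-(methoxymethoxy)phenyl]oxirane-2-carboxylate | [K+].[O-]C(=O)[C@@H]1O[C@H]1c1ccc(OCOC)cc1 | intermediate
19 | 4-geranyl-3,5-bis(methoxymethoxy)-1,2-didehydrobenzene (aryne) | COCOC1=CC#CC(OCOC)=C1C/C=C(\C)CCC=C(C)C | intermediate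
20 | potassium salt of the C2 aryl anion of 4-geranyl-3,5-bis(methoxymethoxy)phenyl (2R,3S)-3-[4-(methoxymethoxy)phenyl]oxirane-2-carboxylate | [K+].COCOc1cc(OC(=O)[C@@H]2O[C@H]2c2ccc(OCOC)cc2)[c-]c(OCOC)c1C/C=C(\C)CCC=C(C)C | intermediate
21 | potassium 4-geranyl-3,5-bis(methoxymethoxy)-2-{(2R,3S)-3-[4-(methoxymethoxy)phenyl]oxirane-2-carbonyl}phenolate | [K+].COCOc1cc([O-])c(C(=O)[C@@H]2O[C@H]2c2ccc(OCOC)cc2)c(OCOC)c1C/C=C(\C)CCC=C(C)C | intermediate
22 | (2R,3R)-6-geranyl-3-hydroxy-5,7-bis(methoxymethoxy)-2-[4-(methoxymethoxy)phenyl]-2,3-dihydro-4H-chromen-4-one | CC(C)=CCC/C(C)=C/Cc1c(OCOC)cc2c(c1OCOC)C(=O)[C@H](O)[C@@H](c1ccc(OCOC)cc1)O2 | intermediate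
23 | bonnaniol, (2R,3R)-6-geranyl-3,5,7-trihydroxy-2-(4-hydroxyphenyl)-2,3-dihydro-4H-chromen-4-one | CC(C)=CCC/C(C)=C/Cc1c(O)cc2c(c1O)C(=O)[C@H](O)[C@@H](c1ccc(O)cc1)O2 | target

**Step count and risks**

Total step count: 12. Longest linear sequence: 9 steps (steps 1–7, 11 and 12).

Steps most likely to fail:

1. Step 11 (proposed new method). The aryl anion may be protonated before the acyl shift, which would stop the cascade at the aryl ester. The phenoxide may open the epoxide at the α-carbon (5-exo), or the product alkoxide may undergo base-induced ring contraction. Fallback by known chemistry, setting out from 14: aryne C–O insertion into acetic acid (CsF, THF, 125 °C, sealed tube) should give the 2'-hydroxyacetophenone F1. Allyl bromide and K2CO3 in DMF give the allyl ether F2. Claisen–Schmidt condensation with commercial 4-(methoxymethoxy)benzaldehyde (KOH, EtOH) gives the E-chalcone F3. Juliá–Colonna epoxidation (poly-L-leucine, urea–H2O2, DBU, THF) should give the (αR,βS)-epoxy ketone F4. Deallylation with Pd(PPh3)4 and morpholine releases the phenol F5 under neutral conditions. F5 is then closed with pyridinium p-toluenesulfonate in CH2Cl2 at the benzylic carbon with inversion; acid catalysis favours the 6-endo mode. The fallback comes back to the route at 22.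

2. Step 6. The silyl triflate used for N-protection may strip a MOM ether, or incompletely N-silylated carbamate may fragment to isocyanate and phenoxide when the base is added. Fallback, setting out from 7: NaH and Et2NCOCl in THF give the tertiary carbamate F6, which needs no N-protection. s-BuLi and TMEDA at −78 °C give the aryllithium F7, and TMSCl gives the silyl carbamate F8. Reductive cleavage with LiAlH4 in THF gives the phenol 13, now isolated. NaH and PhNTf2 then convert 13 into 14, where the fallback comes back to the route.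

3. Step 12. The geranyl chain may cyclise onto the neighbouring phenols under protic acid, or C2 and C3 may epimerise during prolonged acid exposure. Fallback, setting out from 22: TMSOTf and 2,2'-bipyridyl in CH2Cl2 at 0 °C → rt exchange the three aryl MOM ethers for silyl ethers under non-protic conditions and silylate the 3-OH, giving the tetrakis(trimethylsilyl) ether F9. Hydrolysis in MeOH–water at neutral pH then gives 23, where the fallback comes back to the route.

Further compounds
F1 | step 11 | 1-[3-geranyl-6-hydroxy-2,4-bis(methoxymethoxy)phenyl]ethan-1-one | CC(=O)c1c(O)cc(OCOC)c(C/C=C(\C)CCC=C(C)C)c1OCOC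
F2 | step 11 | 1-[3-geranyl-2,4-bis(methoxymethoxy)-6-(prop-2-en-1-yloxy)phenyl]ethan-1-one | CC(=O)c1c(OCC=C)cc(OCOC)c(C/C=C(\C)CCC=C(C)C)c1OCOC
F3 | step 11 | (2E)-1-[3-geranyl-2,4-bis(methoxymethoxy)-6-(prop-2-en-1-yloxy)phenyl]-3-[4-(methoxymethoxy)phenyl]prop-2-en-1-one | O=C(/C=C/c1ccc(OCOC)cc1)c1c(OCC=C)cc(OCOC)c(C/C=C(\C)CCC=C(C)C)c1OCOC
F4 | step 11 | [3-geranyl-2,4-bis(methoxymethoxy)-6-(prop-2-en-1-yloxy)phenyl]{(2R,3S)-3-[4-(methoxymethoxy)phenyl]oxiran-2-yl}methanone | O=C([C@@H]1O[C@H]1c1ccc(OCOC)cc1)c1c(OCC=C)cc(OCOC)c(C/C=C(\C)CCC=C(C)C)c1OCOC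
F5 | step 11 | [3-geranyl-6-hydroxy-2,4-bis(methoxymethoxy)phenyl]{(2R,3S)-3-[4-(methoxymethoxy)phenyl]oxiran-2-yl}methanone | O=C([C@@H]1O[C@H]1c1ccc(OCOC)cc1)c1c(O)cc(OCOC)c(C/C=C(\C)CCC=C(C)C)c1OCOC
F6 | step 6 | 4-geranyl-3,5-bis(methoxymethoxy)phenyl N,N-diethylcarbamate | CCN(CC)C(=O)Oc1cc(OCOC)c(C/C=C(\C)CCC=C(C)C)c(OCOC)c1
F7 | step 6 | 2-lithio derivative of 4-geranyl-3,5-bis(methoxymethoxy)phenyl N,N-diethylcarbamate | CCN(CC)C(=O)Oc1cc(OCOC)c(C/C=C(\C)CCC=C(C)C)c(OCOC)c1[Li]
F8 | step 6 | 4-geranyl-3,5-bis(methoxymethoxy)-2-(trimethylsilyl)phenyl N,N-diethylcarbamate | CCN(CC)C(=O)Oc1cc(OCOC)c(C/C=C(\C)CCC=C(C)C)c(OCOC)c1[Si](C)(C)C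
F9 | step 12 | (2R,3R)-6-geranyl-3,5,7-tris(trimethylsilyloxy)-2-[4-(trimethylsilyloxy)phenyl]-2,3-dihydro-4H-chromen-4-one | CC(C)=CCC/C(C)=C/Cc1c(O[Si](C)(C)C)cc2c(c1O[Si](C)(C)C)C(=O)[C@H](O[Si](C)(C)C)[C@@H](c1ccc(O[Si](C)(C)C)cc1)O2
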